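**Compound numbers used throughout**

1 propargyl alcohol · 2 4-iodo-1,2-dimethoxybenzene · 3 3-(3,4-dimethoxyphenyl)prop-2-yn-1-ol · 4 (E)-3,4-dimethoxycinnamaldehyde · 5 oxa-Michael adduct (not isolated) · 6 benzylidene tetrahydrofuran carbaldehyde · 7 benzylidene alcohol · 8 silyl ether of 7 · 9 saturated silyl ether · 10 saturated alcohol · 11 angelic acid · 12 leoligin.

Ring atoms of the target: O1, C2 (aryl), C3 (carries the arm C6), C4 (carries C7–aryl), C5.

## Analysis of the target

Leoligin (12) is a lignan built on one tetrahydrofuran ring (O1, C2–C5). C2 carries a 3,4-dimethoxyphenyl group, C3 an acyloxymethyl arm (C6) esterified with angelic acid (11), and C4 a 3,4-dimethoxybenzyl group (C7–aryl). The three stereocentres are contiguous and 2S,3R,4R: the aryl group on C2 is trans to the C3 arm, and the C3 arm is cis to the benzyl group on C4. The 2,3-trans relation is the relaxed one, but the 3,4-cis relation cannot be reached by equilibration because nothing acidifies C4, so it has to be built kinetically. The angelate is the most delicate group: its Z alkene turns into the E isomer (tiglate) when the acyl group is activated or a nucleophile adds reversibly, and it would not survive a hydrogenation. The C2–O1 bond is a benzylic ether to an electron-rich arene, so it can ionise under acid, which would cost the C2 configuration, and it can be cleaved by hydrogenolysis. The hard part is to introduce absolute configuration at C2, which has no neighbouring functional group to hold on to, and then to relay it to C3 and C4. The strategy rests on two features: C2 is benzylic, bears O1 and lies β to C6, which is the pattern of an alcohol added to the β-carbon of a cinnamaldehyde; and C5–C4–C7–aryl is the carbon chain of an aryl propargylic alcohol whose oxygen is O1.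

## Retrosynthetic reasoning

**12 ⇒ 10 + 11.** The bond between C6 and the ester oxygen is cut first. The angelate must go on last, because it is the only group that neither a hydrogenation nor a basic or acidic step would spare. The forward reaction has to join the primary alcohol 10 and the acid 11 without turning 11 into an acyl electrophile; a Mitsunobu esterification, which activates the alcohol, does this.

**10 ⇒ 9 ⇒ 8.** The C4–H and C7–H bonds are removed, which replaces the stereocentre C4 by a C4=C7 double bond conjugated with the benzyl arene. This erases the hardest stereocentre and leaves a benzylidene whose two faces are distinguished by the adjacent C3 arm. The forward reaction has to add hydrogen to the face away from that arm, which places the benzyl group cis to it. A bulky silyl ether on C6 (9 and 8) strengthens the bias and removes a free hydroxyl that could bind to the catalyst surface and pull hydrogen to the wrong face.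

**8 ⇒ 7 ⇒ 6.** These are changes of protecting group and oxidation state only: silyl ether back to alcohol 7, alcohol back to aldehyde 6. The aldehyde level at C6 is what the ring construction needs, since a formyl group makes C2 electrophilic as an iminium ion and C3 nucleophilic as an enamine. The forward reduction has to be faster than any loss of the C3 configuration or of the alkene position, because in 6 the C3 hydrogen is both α to the formyl group and allylic.

**6 ⇒ 3 + 4 (through 5).** The bonds O1–C2 and C3–C4 are cut. This divides the ring into two pieces of eleven carbons each, every one with its own arene: the enal 4 supplies C2, C3 and C6, and the alkynol 3 supplies O1, C5, C4 and C7. No other pair of cuts gives two fragments this simple, and both bonds can be made under one set of catalysts (amine and palladium co-catalysis). The forward reaction has to add the hydroxyl of 3 to the β-carbon of 4 with control of C2, then close the ring by attack of the enamine carbon of adduct 5 on the alkyne. Since alcohol additions to enals are reversible, the ring closure also has to pull the equilibrium forward. The aryl cap on the alkyne is the future benzyl arene and keeps the new alkene outside the ring.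

**3 ⇒ 1 + 2.** The bond between the alkyne carbon and the arene is cut. Sonogashira coupling of 1 with 2 makes it in one step from two commercial compounds, so that the whole risk of the route lies in the ring-forming step.

## Alternatives that were turned down

**Alternative 1: radical ring closure with arylation at C7.**
- Disconnection: C3–C4 and C7–aryl in one step.
- Forward key step: the secondary iodide A2, a silyl-protected 3-allyloxy-3-aryl-2-iodopropanol with C2 already in place, would react with aryl iodide 2 under NiI2, 4,4′-di-tert-butyl-2,2′-bipyridine and manganese powder. The C3 radical would close 5-exo-trig onto the allyl ether, and the primary C7 radical would be taken up by nickel and arylated, giving silyl ether A1, which is the same compound as 9.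
- For it: two carbon–carbon bonds and the ring form together; the saturated skeleton is reached directly, with no alkene to reduce and no aldehyde that can isomerise; only desilylation and esterification remain.
- Against it: C2 has to be bought before the key step, so A2 needs an enantioenriched aryl carbinol, O-allylation and installation of the iodide next to a silyl ether, several steps in all. C3 and C4 are both fixed in one irreversible radical closure. The trans relation to C2 is well founded, but the cis relation between the C3 arm and the new C7 group rests on the intrinsically small preference of 1-substituted hexenyl-type radicals, and neither centre can be corrected afterwards. A β-allyloxy alkylnickel species can also expel allyloxide instead of cyclising.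
- Comparison: this alternative is stronger in the endgame, two steps after the key step against five. The chosen route offers a one-step precursor, catalyst control of C2 inside the ring-forming step, an epimerisable C3, and a separate, sterically well-defined step for C4.

**Alternative 2: carbonyl ylide cycloaddition to a menthyloxy butenolide.**
- Disconnection: C2–C3 and C4–C5.
- Forward key step: CsF would release the ylide from the α-chloro silylmethyl ether A4, and the ylide would add across the alkene of the menthyloxyfuranone A5 to give the cis-fused furofuranone A3.
- For it: one metal-free step makes the ring and all three ring stereocentres; the cis ring fusion guarantees the 3,4-cis relation by geometry instead of by facial selectivity; the acetal substituent steers the ylide to the opposite face.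
- Against it: the ylide is unsymmetrical and must bond through its aryl-bearing terminus to the α-carbon of the butenolide, with the aryl group exo, and neither orientation has a strong electronic cause. In A3, C7 is an acetal carbon without its arene. The acetal must be opened, an aryl nucleophile added, and the resulting benzylic alcohol deoxygenated beside the equally benzylic C2–O1 ether. C6 must also be reduced from the lactone level. The natural enantiomer requires the (1S,2R,5S)-menthyl group in A5, that of (+)-menthol, the less common enantiomer, in stoichiometric amount.
- Comparison: this alternative is stronger on the 3,4-cis relation. The chosen route carries the C7 arene from the start, has C6 one reduction away from the target level, needs no auxiliary and is clearly shorter after the key step.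

**Alternative 3: photo-Wolff ring contraction of a pyranone.**
- Disconnection: C3–C4, made by a 1,2-shift that contracts a six-membered ring.
- Forward key step: irradiation of the diazoketone A7 in methanol would expel nitrogen, the benzyl-bearing ring carbon would migrate from the carbonyl carbon to the carbene carbon, and methanol would trap the ketene as the methyl ester A6.
- For it: a catalytic asymmetric hetero-Diels–Alder reaction of an aromatic aldehyde can set C2. The benzyl-bearing carbon is α to the ketone and settles trans to the aryl group across the pyranone. The migration goes with retention, so C4 arrives secure. Reduction of A6 gives 10 directly.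
- Against it: C3 is created when methanol protonates the ketene-derived enol. It is flanked by substituents on opposite faces, so each C3 epimer has one cis neighbour and neither kinetic protonation nor equilibration of the ester has a strong preference. The carbene lies next to the C2–H bond of a benzylic ether, so a 1,2-hydrogen shift competes with the ring contraction. A substituted diene, a conjugate reduction and a two-stage diazo transfer precede the key step, and diazo handling and photochemistry are needed.
- Comparison: this alternative is stronger on the relation between C2 and C4, which is set thermodynamically and transferred with retention. The chosen route offers an unambiguous C3, since at the time it is set only one neighbour is substituted and the centre can equilibrate, together with fewer steps.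

Key step: step 2

Assumption: the (S)-configured diphenylprolinol silyl ether is taken to give the 2S series, by the usual shielding model for additions to the β-carbon of cinnamaldehyde-derived iminium ions; if the dynamic ring closure selected the other epimer, the enantiomeric catalyst would be used.

## Route

Step 1
Reactants: 1 propargyl alcohol; 2 4-iodo-1,2-dimethoxybenzene
Product: 3 3-(3,4-dimethoxyphenyl)prop-2-yn-1-ol
Conditions: Pd(PPh3)2Cl2 (2 mol %), CuI (4 mol %), Et3N, THF, rt, degassed
Reagents that add atoms: none
Why: Sonogashira coupling: oxidative addition of the aryl iodide to zerovalent palladium, transmetalation from the copper acetylide of 1 and reductive elimination; aryl iodides couple at room temperature and the free hydroxyl is tolerated. No stereocentre is formed.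

Step 2
Reactants: 3 3-(3,4-dimethoxyphenyl)prop-2-yn-1-ol; 4 (E)-3-(3,4-dimethoxyphenyl)prop-2-enal
Product: 6 (2S,3S,4E)-2-(3,4-dimethoxyphenyl)-4-(3,4-dimethoxybenzylidene)tetrahydrofuran-3-carbaldehyde, via oxa-Michael adduct 5 (not isolated)
Conditions: (S)-2-[diphenyl(trimethylsilyloxy)methyl]pyrrolidine (20 mol %), Pd(PPh3)4 (5 mol %), PhCO2H (20 mol %), CHCl3, 4 °C, N2; crude solution taken on at once
Reagents that add atoms: none
Why: Proposed new method: 4 and the amine form an E iminium ion, the hydroxyl of 3 adds reversibly to its β-carbon to give the enamine of 5 (O1–C2), and the enamine carbon attacks the palladium-bound alkyne at its proximal carbon (C3–C4) anti to the metal, after which protonolysis of the vinylpalladium species and hydrolysis release 6 and both catalysts; the closest known reaction type is the amine and palladium co-catalysed oxa-Michael and carbocyclisation of enals with propargyl alcohol itself, extended here to an alkyne that carries an aryl cap. The tetrahydrofuran ring closes 5-exo-dig, since the three-atom tether from the enamine carbon reaches only the proximal alkyne carbon without strain. C2 is controlled by the catalyst, whose diphenyl(silyloxy)methyl group blocks one face of the iminium ion so that oxygen enters from the other, and because the addition is reversible while the ring closure is not, both epimers of 5 are drained through the faster-cyclising 2S enamine. C3 is controlled by C2: the formyl-bearing carbon takes up the trans position relative to the aryl group in the ring closure and, being epimerisable through the enamine, is held there by thermodynamics as well. Anti addition of carbon and palladium across the alkyne followed by protonolysis with retention places the benzylidene aryl group cis to C3, the E geometry. The step needs 5-exo over 6-endo closure and retention of the exocyclic alkene against migration into conjugation with the formyl group; the short tether secures the first, and conjugation with the dimethoxyphenyl ring together with low temperature and immediate reduction in step 3 is relied on for the second.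

Step 3
Reactants: 6 (2S,3S,4E)-2-(3,4-dimethoxyphenyl)-4-(3,4-dimethoxybenzylidene)tetrahydrofuran-3-carbaldehyde
Product: 7 [(2S,3R,4E)-2-(3,4-dimethoxyphenyl)-4-(3,4-dimethoxybenzylidene)tetrahydrofuran-3-yl]methanol
Conditions: NaBH4, MeOH, −20 → 0 °C, on crude 6
Reagents that add atoms: none
Why: Hydride reduction of the aldehyde; at low temperature addition to the formyl group should be much faster than deprotonation at C3, so the 2,3-trans configuration and the exocyclic alkene are carried into the alcohol, in which C3 is no longer acidic. The aryl ethers and the styrenyl alkene are inert to NaBH4.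

Step 4
Reactants: 7 [(2S,3R,4E)-2-(3,4-dimethoxyphenyl)-4-(3,4-dimethoxybenzylidene)tetrahydrofuran-3-yl]methanol
Product: 8 tert-butyl{[(2S,3R,4E)-2-(3,4-dimethoxyphenyl)-4-(3,4-dimethoxybenzylidene)tetrahydrofuran-3-yl]methoxy}dimethylsilane
Conditions: TBSCl, imidazole, DMF, rt
Reagents that add atoms: tert-butyldimethylsilyl chloride (TBSCl), CC(C)(C)[Si](C)(C)Cl
Why: Imidazole-promoted silylation of a primary alcohol; the silyl ether removes the hydroxyl that could hold the substrate to a metal surface by the wrong face and adds bulk on the C3 arm for step 5.

Step 5
Reactants: 8 tert-butyl{[(2S,3R,4E)-2-(3,4-dimethoxyphenyl)-4-(3,4-dimethoxybenzylidene)tetrahydrofuran-3-yl]methoxy}dimethylsilane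
Product: 9 tert-butyl{[(2S,3R,4R)-4-(3,4-dimethoxybenzyl)-2-(3,4-dimethoxyphenyl)tetrahydrofuran-3-yl]methoxy}dimethylsilane
Conditions: H2 (1 atm), 5 % Pd/C, EtOAc, Et3N (1 %), rt
Reagents that add atoms: none
Why: Heterogeneous catalytic hydrogenation of the trisubstituted styrenyl alkene; allylic strain with the aryl group on C7, which is cis to C3, turns the silyloxymethyl arm out of the alkene plane, so the catalyst should bind the opposite face and deliver both hydrogens there, which sets C4 as R with the benzyl group cis to the C3 arm. Low pressure and the amine additive are chosen to hold back hydrogenolysis of the benzylic C2–O1 bond.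

Step 6
Reactants: 9 tert-butyl{[(2S,3R,4R)-4-(3,4-dimethoxybenzyl)-2-(3,4-dimethoxyphenyl)tetrahydrofuran-3-yl]methoxy}dimethylsilane
Product: 10 [(2S,3R,4R)-4-(3,4-dimethoxybenzyl)-2-(3,4-dimethoxyphenyl)tetrahydrofuran-3-yl]methanol
Conditions: TBAF, THF, 0 °C → rt
Reagents that add atoms: none
Why: Fluoride-induced desilylation, driven by the Si–F bond; nothing else in 9 reacts with fluoride and no stereocentre is touched.

Step 7
Reactants: 10 [(2S,3R,4R)-4-(3,4-dimethoxybenzyl)-2-(3,4-dimethoxyphenyl)tetrahydrofuran-3-yl]methanol; 11 angelic acid, (Z)-2-methylbut-2-enoic acid
Product: 12 leoligin, [(2S,3R,4R)-4-(3,4-dimethoxybenzyl)-2-(3,4-dimethoxyphenyl)tetrahydrofuran-3-yl]methyl (Z)-2-methylbut-2-enoate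
Conditions: PPh3, DIAD, THF, 0 °C → rt
Reagents that add atoms: none
Why: Mitsunobu esterification: the primary alcohol becomes an alkoxyphosphonium ion and is displaced by the angelate anion, so the acid is never turned into an acyl electrophile, the usual path by which the Z alkene goes over to the tiglate. C6 is not a stereocentre and the three ring stereocentres are untouched.

## Compound list

1 | propargyl alcohol (prop-2-yn-1-ol) | C#CCO | starting material
2 | 4-iodo-1,2-dimethoxybenzene | COc1ccc(I)cc1OC | starting material
3 | 3-(3,4-dimethoxyphenyl)prop-2-yn-1-ol | COc1ccc(C#CCO)cc1OC | intermediate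
4 | (E)-3-(3,4-dimethoxyphenyl)prop-2-enal (3,4-dimethoxycinnamaldehyde) | COc1ccc(/C=C/C=O)cc1OC | starting material
5 | (3S)-3-(3,4-dimethoxyphenyl)-3-{[3-(3,4-dimethoxyphenyl)prop-2-yn-1-yl]oxy}propanal (oxa-Michael adduct; the epimer that cyclises, in equilibrium with its 3R epimer and held in the flask as the enamine of the catalyst) | O=CC[C@H](OCC#Cc1ccc(OC)c(OC)c1)c1ccc(OC)c(OC)c1 | intermediate
6 | (2S,3S,4E)-2-(3,4-dimethoxyphenyl)-4-(3,4-dimethoxybenzylidene)tetrahydrofuran-3-carbaldehyde (2,3-trans) | O=C[C@H]1/C(=C\c2ccc(OC)c(OC)c2)CO[C@@H]1c1ccc(OC)c(OC)c1 | intermediate
7 | [(2S,3R,4E)-2-(3,4-dimethoxyphenyl)-4-(3,4-dimethoxybenzylidene)tetrahydrofuran-3-yl]methanol | OC[C@H]1/C(=C\c2ccc(OC)c(OC)c2)CO[C@@H]1c1ccc(OC)c(OC)c1 | intermediate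
8 | tert-butyl{[(2S,3R,4E)-2-(3,4-dimethoxyphenyl)-4-(3,4-dimethoxybenzylidene)tetrahydrofuran-3-yl]methoxy}dimethylsilane | CC(C)(C)[Si](C)(C)OC[C@H]1/C(=C\c2ccc(OC)c(OC)c2)CO[C@@H]1c1ccc(OC)c(OC)c1 | intermediate
9 | tert-butyl{[(2S,3R,4R)-4-(3,4-dimethoxybenzyl)-2-(3,4-dimethoxyphenyl)tetrahydrofuran-3-yl]methoxy}dimethylsilane | CC(C)(C)[Si](C)(C)OC[C@H]1[C@@H](Cc2ccc(OC)c(OC)c2)CO[C@@H]1c1ccc(OC)c(OC)c1 | intermediate
10 | [(2S,3R,4R)-4-(3,4-dimethoxybenzyl)-2-(3,4-dimethoxyphenyl)tetrahydrofuran-3-yl]methanol | OC[C@H]1[C@@H](Cc2ccc(OC)c(OC)c2)CO[C@@H]1c1ccc(OC)c(OC)c1 | intermediate
11 | angelic acid, (Z)-2-methylbut-2-enoic acid | C/C=C(/C)C(=O)O | starting material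
12 | leoligin, [(2S,3R,4R)-4-(3,4-dimethoxybenzyl)-2-(3,4-dimethoxyphenyl)tetrahydrofuran-3-yl]methyl (Z)-2-methylbut-2-enoate | C/C=C(/C)C(=O)OC[C@H]1[C@@H](Cc2ccc(OC)c(OC)c2)CO[C@@H]1c1ccc(OC)c(OC)c1 | target

## Step count and least certain steps

Total: 7 steps. Longest linear sequence: 7 steps (steps 1 to 7, from 1 and 2); 4 and 11 enter as purchased compounds.

**Step 2 (key step, proposed new method).**
- What may go wrong: the ring closure may be too slow. The alcohol addition lies on the side of the starting materials, so nothing accumulates unless the enamine adds quickly to the alkyne, and an internal alkyne with an electron-rich aryl cap is a poorer acceptor than a terminal one. The same aryl group polarises the alkyne towards attack at C7, which would favour 6-endo closure. Once the product has formed, the amine can convert it into a dienamine, and protonation of that at C7 would move the alkene into the ring and erase C3.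
- Fallback (known chemistry; sets out from 3, returns at 7):
  - Appel bromination (CBr4, PPh3, CH2Cl2) converts 3 into 4-(3-bromoprop-1-yn-1-yl)-1,2-dimethoxybenzene F1.
  - Addition of vinylmagnesium bromide to commercial 3,4-dimethoxybenzaldehyde gives racemic 1-(3,4-dimethoxyphenyl)prop-2-en-1-ol F2. Lipase-catalysed acetylation (Burkholderia cepacia lipase, vinyl acetate) removes the R enantiomer as its acetate and leaves (S)-1-(3,4-dimethoxyphenyl)prop-2-en-1-ol F3.
  - Williamson etherification of F3 with F1 (NaH, THF) gives 4-[(1S)-1-{[3-(3,4-dimethoxyphenyl)prop-2-yn-1-yl]oxy}prop-2-en-1-yl]-1,2-dimethoxybenzene F4.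
  - Epoxidation of the terminal alkene with mCPBA gives 2-[(R)-(3,4-dimethoxyphenyl){[3-(3,4-dimethoxyphenyl)prop-2-yn-1-yl]oxy}methyl]oxirane F5 as a mixture of epoxide epimers.
  - Cp2TiCl, made in the flask from Cp2TiCl2 and zinc dust in THF, opens the epoxide by electron transfer from trivalent titanium. The epoxide stereocentre is lost in the resulting C3 radical, so both epimers converge. The radical closes 5-exo-dig onto the aryl alkyne trans to the C2 aryl group, and reduction of the vinyl radical gives 7 after aqueous work-up. The alkene geometry from this sequence does not matter, since step 5 removes it.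

**Step 3.**
- What may go wrong: migration of the alkene into conjugation, or epimerisation at C3, in the basic borohydride medium before hydride transfer is complete, because the C3 hydrogen of 6 is both α to the formyl group and allylic.
- Fallback (sets out from 6, returns at 7): Pinnick oxidation (NaClO2, NaH2PO4, 2-methyl-2-butene, t-BuOH/H2O), run in a weakly acidic buffer where enolisation is slow, gives (2S,3S,4E)-2-(3,4-dimethoxyphenyl)-4-(3,4-dimethoxybenzylidene)tetrahydrofuran-3-carboxylic acid F6. Its carboxylate is far less prone to α-deprotonation, and LiAlH4 in THF reduces it to 7.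

**Step 5.**
- What may go wrong: insufficient facial discrimination, since the C2 aryl group lies on the face from which hydrogen has to come, or hydrogenolysis of the benzylic C2–O1 bond or of the allylic C5–O1 bond on palladium before the alkene is saturated.
- Fallback (sets out from 8, returns at 9): hydrogen-atom-transfer hydrogenation with Mn(dpm)3 (dpm = 2,2,6,6-tetramethylheptane-3,5-dionate), PhSiH3 and t-BuOOH in i-PrOH. A bulky metal hydride delivers a hydrogen atom to C4 from the open face to give the benzylic C7 radical, which is then reduced. No metal surface is involved, so C–O hydrogenolysis is not possible. No new compound is made.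

**Step 7.**
- What may go wrong: isomerisation of the Z alkene to the E geometry through reversible addition of the phosphine or the betaine to the unsaturated acid, or slow displacement at the β-branched primary carbon C6.
- Fallback (sets out from 10, returns at 12): mesylation (MsCl, Et3N, CH2Cl2, 0 °C) gives [(2S,3R,4R)-4-(3,4-dimethoxybenzyl)-2-(3,4-dimethoxyphenyl)tetrahydrofuran-3-yl]methyl methanesulfonate F7. Displacement with caesium angelate, made from 11 and Cs2CO3 in DMF at 50 °C, gives 12 without any phosphine and without activation of the acyl group.

## Further compounds

F1 | step 2 | 4-(3-bromoprop-1-yn-1-yl)-1,2-dimethoxybenzene | COc1ccc(C#CCBr)cc1OC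
F2 | step 2 | racemic 1-(3,4-dimethoxyphenyl)prop-2-en-1-ol | COc1ccc(C(O)C=C)cc1OC
F3 | step 2 | (S)-1-(3,4-dimethoxyphenyl)prop-2-en-1-ol | COc1ccc([C@@H](O)C=C)cc1OC
F4 | step 2 | 4-[(1S)-1-{[3-(3,4-dimethoxyphenyl)prop-2-yn-1-yl]oxy}prop-2-en-1-yl]-1,2-dimethoxybenzene | C=C[C@H](OCC#Cc1ccc(OC)c(OC)c1)c1ccc(OC)c(OC)c1
F5 | step 2 | 2-[(R)-(3,4-dimethoxyphenyl){[3-(3,4-dimethoxyphenyl)prop-2-yn-1-yl]oxy}methyl]oxirane, both epoxide epimers | C1OC1[C@H](OCC#Cc2ccc(OC)c(OC)c2)c2ccc(OC)c(OC)c2
F6 | step 3 | (2S,3S,4E)-2-(3,4-dimethoxyphenyl)-4-(3,4-dimethoxybenzylidene)tetrahydrofuran-3-carboxylic acid | OC(=O)[C@H]1/C(=C\c2ccc(OC)c(OC)c2)CO[C@@H]1c1ccc(OC)c(OC)c1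
F0 | step 5 | none | none
F7 | step 7 | [(2S,3R,4R)-4-(3,4-dimethoxybenzyl)-2-(3,4-dimethoxyphenyl)tetrahydrofuran-3-yl]methyl methanesulfonate | CS(=O)(=O)OC[C@H]1[C@@H](Cc2ccc(OC)c(OC)c2)CO[C@@H]1c1ccc(OC)c(OC)c1
A1 | alternative 1 | tert-butyl{[(2S,3R,4R)-4-(3,4-dimethoxybenzyl)-2-(3,4-dimethoxyphenyl)tetrahydrofuran-3-yl]methoxy}dimethylsilane (identical with 9) | CC(C)(C)[Si](C)(C)OC[C@H]1[C@@H](Cc2ccc(OC)c(OC)c2)CO[C@@H]1c1ccc(OC)c(OC)c1
A2 | alternative 1 | tert-butyl{[(3R)-3-(allyloxy)-3-(3,4-dimethoxyphenyl)-2-iodopropyl]oxy}dimethylsilane, either epimer at the iodide carbon | CC(C)(C)[Si](C)(C)OCC(I)[C@H](OCC=C)c1ccc(OC)c(OC)c1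
A3 | alternative 2 | cis-fused 6-(3,4-dimethoxyphenyl)-3-[(1S,2R,5S)-menthyloxy]tetrahydro-1H,3H-furo[3,4-c]furan-1-one | O=C1[C@H]2[C@H](CO[C@@H]2c3ccc(OC)c(OC)c3)[C@@H](O[C@H]4C[C@@H](C)CC[C@@H]4C(C)C)O1
A4 | alternative 2 | {[chloro(3,4-dimethoxyphenyl)methoxy]methyl}trimethylsilane | COc1ccc(C(Cl)OC[Si](C)(C)C)cc1OC
A5 | alternative 2 | (5S)-5-{[(1S,2R,5S)-2-isopropyl-5-methylcyclohexyl]oxy}furan-2(5H)-one | O=C1C=C[C@@H](O[C@H]2C[C@@H](C)CC[C@@H]2C(C)C)O1
A6 | alternative 3 | methyl (2S,3S,4R)-4-(3,4-dimethoxybenzyl)-2-(3,4-dimethoxyphenyl)tetrahydrofuran-3-carboxylate | COC(=O)[C@H]1[C@@H](Cc2ccc(OC)c(OC)c2)CO[C@@H]1c1ccc(OC)c(OC)c1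
A7 | alternative 3 | (2R,5S)-3-diazo-5-(3,4-dimethoxybenzyl)-2-(3,4-dimethoxyphenyl)tetrahydro-4H-pyran-4-one | [N-]=[N+]=C1C(=O)[C@@H](Cc2ccc(OC)c(OC)c2)CO[C@@H]1c1ccc(OC)c(OC)c1
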